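**Retrosynthetic overview**

1. Target 14 ⇒ ketone 13 (same skeleton, carbinol carbon at the ketone level). A catalyst-controlled reduction sets the carbinol centre and resolves racemic 13.
2. Ketone 13 ⇒ three components in one flask: aryl enone 6, geminal bis(silyl)methallyl reagent 10 and aldehyde 3. The CH2–CMe2 bond comes from Sakurai conjugate addition, the ArCH–CH(C=O) bond from the aldol, and the ArCH–CH= bond from vinylsilane capture of a benzylic cation.
3. Enabling feature: the ring carbon that carries the first coumarin sits on C8 of a 5,7-dimethoxycoumarin, ortho to ring oxygen O1 and to the 7-OMe and para to the 5-OMe, so its C–O bond ionises readily. Its ring neighbour is the α-carbon of an aryl ketone, and the gem-dimethyl ring carbon is the β-carbon of that enone.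
4. Ring order: both coumarin bicycles are bought intact in 1; the cyclohexene is the only ring made (step 5). Enone 6 and aldehyde 3 both come from 1; reagent 10 comes from 7 and 8.

Key step: step 5

Assumption: electrophiles attack 5,7-dimethoxycoumarin at C8 (para to the 5-OMe); in ketone 13 the quaternary CMe2 carbon acts as the large α-substituent (Felkin–Anh), and the twisted aryl group acts as the large carbonyl substituent towards the CBS catalyst.

Step 1
Reactants: 1 5,7-dimethoxycoumarin
Product: 3 5,7-dimethoxy-2-oxo-2H-chromene-8-carbaldehyde, via chloro(methoxy)methyl arene 2 (not isolated)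
Conditions: Cl2CHOMe, TiCl4, CH2Cl2, 0 °C to 23 °C; then ice-water
Reagents that add atoms: dichloromethyl methyl ether ClC(Cl)OC; water O
Why: Rieche formylation (electrophilic aromatic substitution) should go to C8, the ring carbon para to the 5-OMe and ortho to the 7-OMe, and hydrolysis of the α-chloro ether 2 on work-up gives the aldehyde.

Step 2
Reactants: 3 5,7-dimethoxy-2-oxo-2H-chromene-8-carbaldehyde; 4 (2-methylprop-1-en-1-yl)magnesium bromide
Product: 5 rac-8-(1-hydroxy-3-methylbut-2-en-1-yl)-5,7-dimethoxy-2H-chromen-2-one
Conditions: THF, −78 °C; aq. NH4Cl; crude used at once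
Reagents that add atoms: none
Why: 1,2-addition of the alkenyl Grignard reagent to the aldehyde at −78 °C should outrun attack on the lactone, and the racemic carbinol centre it creates is removed in step 3 (Grignard addition).

Step 3
Reactants: 5 rac-8-(1-hydroxy-3-methylbut-2-en-1-yl)-5,7-dimethoxy-2H-chromen-2-one
Product: 6 5,7-dimethoxy-8-(3-methylbut-2-enoyl)-2H-chromen-2-one
Conditions: MnO2, CH2Cl2, 23 °C
Reagents that add atoms: none
Why: MnO2 oxidises the doubly activated allylic benzylic alcohol under neutral conditions, which avoids acid-induced ionisation to the diene (allylic oxidation).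

Step 4
Reactants: 7 chlorobis(trimethylsilyl)methane; 8 2-bromopropene
Product: 10 (2-methylprop-2-ene-1,1-diyl)bis(trimethylsilane), via bis(trimethylsilyl)methylmagnesium chloride 9 (not isolated)
Conditions: Mg, THF, reflux; then 8, Pd(PPh3)4 (3 mol%), THF, 23 to 50 °C
Reagents that add atoms: none
Why: The α-silyl Grignard reagent 9 should couple with the vinyl bromide under zerovalent palladium catalysis without allylic transposition (Kumada–Corriu coupling), the standard way to allylsilanes.

Step 5
Reactants: 6 5,7-dimethoxy-8-(3-methylbut-2-enoyl)-2H-chromen-2-one; 10 (2-methylprop-2-ene-1,1-diyl)bis(trimethylsilane); 3 5,7-dimethoxy-2-oxo-2H-chromene-8-carbaldehyde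
Product: 13 rac-[(1R,2S)-2-(5,7-dimethoxy-2-oxo-2H-chromen-8-yl)-4,6,6-trimethylcyclohex-3-en-1-yl](5,7-dimethoxy-2-oxo-2H-chromen-8-yl)methanone, via titanium enolate 11 (not isolated), via titanium aldolate 12 (not isolated)
Conditions: 6, TiCl4 (2.2 equiv), CH2Cl2, −78 °C, then 10 (1.0 equiv), −78 to −40 °C; then 3·TiCl4 (1.0 equiv), −78 to 0 °C; aq. NaHCO3; DBU (0.2 equiv), CH2Cl2, 23 °C only if cis epimer is present
Reagents that add atoms: none
Why: Proposed new method: TiCl4 chelated between the ketone and the 7-OMe of 6 should trigger Hosomi–Sakurai attack of the CH2 terminus of 10 on the β,β-dimethyl enone carbon (new CH2–CMe2 bond, loss of one Me3Si), leaving a vinylsilane and titanium enolate 11, which adds to aldehyde 3 to give aldolate 12; on warming, the benzylic C–O–Ti bond of 12 (carbon on coumarin C8, ortho to O1 and 7-OMe, para to 5-OMe) ionises, the cation is captured by the silicon-bearing vinyl carbon (new ArCH–CH= bond), and the β-silyl cation expels Me3Si+ so that the double bond can lie only between that CH and the C–Me. The closest known chemistry is the three-component Sakurai–aldol coupling of enone, allylsilane and aldehyde and the vinylsilane-terminated cation–olefin cyclisation of benzylic cations; their fusion into one [3+2+1] hexannulation with a geminal bis(silyl)allyl reagent is the untested part. The cyclohexene closes through a chair transition state in a 6-endo mode with respect to the vinylsilane π bond, Markovnikov attack giving the tertiary β-silyl cation. The aldol stereocentres need no control, since the carbinol centre is erased on ionisation and all four aldol isomers converge, and the new ArCH centre is set relative to the CH(C=O) centre by 1,3-allylic strain in the cation (C–H in the aryl plane, tether on one face, aroyl on the other), which places aryl and aroyl trans-diequatorial; the product is racemic. The step needs conjugate addition before aldol (secured by adding 3 only after 10 is consumed), ionisation at one benzylic carbon only (secured by keeping the other at the ketone level) and a single alkene position (secured by silicon); any cis epimer from an elimination–conjugate-addition side path is expected to equilibrate to the trans ketone with DBU, as known for 2-substituted 6,6-dimethylcyclohex-3-enyl ketones.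

Step 6
Reactants: 13 rac-[(1R,2S)-2-(5,7-dimethoxy-2-oxo-2H-chromen-8-yl)-4,6,6-trimethylcyclohex-3-en-1-yl](5,7-dimethoxy-2-oxo-2H-chromen-8-yl)methanone
Product: 14 8-[(R)-[(1R,2S)-2-(5,7-dimethoxy-2-oxo-2H-chromen-8-yl)-4,6,6-trimethylcyclohex-3-en-1-yl](hydroxy)methyl]-5,7-dimethoxy-2H-chromen-2-one
Conditions: 2-methyl-CBS-oxazaborolidine (0.2 equiv, antipode giving 14), catecholborane (0.6 equiv), toluene, −40 to −20 °C, stopped near half conversion; MeOH, then pH 7 buffer; chromatography (unreacted (1S,2R)-ketone recovered)
Reagents that add atoms: none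
Why: The chosen antipode of the CBS catalyst should deliver hydride to the carbonyl face that gives the (R)-carbinol (aryl as the large group), which for the (1R,2S)-ketone is also the Felkin–Anh face (hydride anti to the quaternary CMe2 carbon), so this matched enantiomer should react fast and give 14 as one enantiomer and diastereomer while the (1S,2R)-ketone is left behind (kinetic resolution by Corey–Bakshi–Shibata reduction).

**Compound list**

1 | 5,7-dimethoxy-2H-chromen-2-one (5,7-dimethoxycoumarin) | COc1cc(OC)c2ccc(=O)oc2c1 | starting material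
2 | 8-[chloro(methoxy)methyl]-5,7-dimethoxy-2H-chromen-2-one (racemic, formed in the flask) | COc1cc(OC)c2ccc(=O)oc2c1C(Cl)OC | intermediate
3 | 5,7-dimethoxy-2-oxo-2H-chromene-8-carbaldehyde | COc1cc(OC)c2ccc(=O)oc2c1C=O | intermediate
4 | (2-methylprop-1-en-1-yl)magnesium bromide (solution in THF) | CC(C)=C[Mg]Br | starting material
5 | rac-8-(1-hydroxy-3-methylbut-2-en-1-yl)-5,7-dimethoxy-2H-chromen-2-one | COc1cc(OC)c2ccc(=O)oc2c1C(O)C=C(C)C | intermediate
6 | 5,7-dimethoxy-8-(3-methylbut-2-enoyl)-2H-chromen-2-one | COc1cc(OC)c2ccc(=O)oc2c1C(=O)C=C(C)C | intermediate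
7 | chlorobis(trimethylsilyl)methane | C[Si](C)(C)C(Cl)[Si](C)(C)C | starting material
8 | 2-bromopropene | CC(Br)=C | starting material
9 | [bis(trimethylsilyl)methyl]magnesium chloride | C[Si](C)(C)C([Mg]Cl)[Si](C)(C)C | intermediate
10 | (2-methylprop-2-ene-1,1-diyl)bis(trimethylsilane) | CC(=C)C([Si](C)(C)C)[Si](C)(C)C | intermediate
11 | trichlorotitanium enolate of 1-(5,7-dimethoxy-2-oxo-2H-chromen-8-yl)-3,3,5-trimethyl-6-(trimethylsilyl)hex-5-en-1-one (enolate and vinylsilane geometry not defined) | COc1cc(OC)c2ccc(=O)oc2c1C(O[Ti](Cl)(Cl)Cl)=CC(C)(C)CC(C)=C[Si](C)(C)C | intermediate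
12 | trichlorotitanium alkoxide of the aldol adduct of 11 and 3 (mixture of all stereoisomers) | COc1cc(OC)c2ccc(=O)oc2c1C(=O)C(C(C)(C)CC(C)=C[Si](C)(C)C)C(O[Ti](Cl)(Cl)Cl)c1c(OC)cc(OC)c2ccc(=O)oc12 | intermediate
13 | rac-[(1R,2S)-2-(5,7-dimethoxy-2-oxo-2H-chromen-8-yl)-4,6,6-trimethylcyclohex-3-en-1-yl](5,7-dimethoxy-2-oxo-2H-chromen-8-yl)methanone (trans; racemate, the (1R,2S) enantiomer is drawn) | COc1cc(OC)c2ccc(=O)oc2c1[C@H]1C=C(C)CC(C)(C)[C@@H]1C(=O)c1c(OC)cc(OC)c2ccc(=O)oc12 | intermediate
14 | 8-[(R)-[(1R,2S)-2-(5,7-dimethoxy-2-oxo-2H-chromen-8-yl)-4,6,6-trimethylcyclohex-3-en-1-yl](hydroxy)methyl]-5,7-dimethoxy-2H-chromen-2-one (IN0553) | COc1cc(OC)c2ccc(=O)oc2c1[C@H]1C=C(C)CC(C)(C)[C@@H]1[C@@H](O)c1c(OC)cc(OC)c2ccc(=O)oc12 | target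

**Step count and risks**

Total steps: 6. Longest linear sequence: 5 steps (1 → 3 → 5 → 6 → 13 → 14; step 4 is a one-step branch).

Steps most likely to fail:

1. Step 5 (Proposed new method). What may go wrong: retro-aldol or incomplete aldol of the hindered titanium enolate, protodesilylation of the vinylsilane before ring closure, or reaction of unconsumed 10 with the aldehyde. Fallback with known chemistry, setting out from 3 and 6 and returning at 13: aldehyde 3 would be olefinated with diethyl (2-methylallyl)phosphonate (NaH, THF, Horner–Wadsworth–Emmons) to 5,7-dimethoxy-8-[(1E)-3-methylbuta-1,3-dien-1-yl]-2H-chromen-2-one F1. Diels–Alder reaction of F1 with enone 6 (Me2AlCl, CH2Cl2, −20 °C, or toluene, 110 °C) should follow the ortho/para rule and give, through the endo transition state, the racemic cis ketone F2. DBU should then equilibrate F2 to the trans ketone 13.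

2. Step 6. What may go wrong: poor discrimination between the two ketone enantiomers by the catalyst, or hydride delivery to the other carbonyl face if the aryl-bearing ring carbon rather than CMe2 shields the ketone. Fallback, setting out from 13 and returning at 14: Luche reduction (NaBH4, CeCl3·7H2O, MeOH–CH2Cl2, −40 °C) under substrate control would give the racemic alcohol F3. Esterification with (S)-2-methoxy-2-phenylacetic acid (DCC, DMAP, CH2Cl2) would give two diastereomeric esters, the ester of 14, F4, and the ester of its enantiomer, F5, to be separated by chromatography or crystallisation. Cleavage of F4 with LiOH (THF–H2O, 0 °C), then acidification with HCl to re-close any opened lactone, should return 14.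

3. Step 2. What may go wrong: ionisation and dehydration of the doubly activated allylic benzylic alcohol during work-up, and competing attack of the Grignard reagent on the lactone. Fallback, setting out from 1 and returning at 6: Friedel–Crafts acylation of 1 with 3-methylbut-2-enoyl chloride (SnCl4, CH2Cl2, 0 °C) at C8 would give enone 6 directly, with no alcohol intermediate.

**Further compounds**

F1 | step 5 | 5,7-dimethoxy-8-[(1E)-3-methylbuta-1,3-dien-1-yl]-2H-chromen-2-one | COc1cc(OC)c2ccc(=O)oc2c1/C=C/C(C)=C
F2 | step 5 | rac-[(1S,2S)-2-(5,7-dimethoxy-2-oxo-2H-chromen-8-yl)-4,6,6-trimethylcyclohex-3-en-1-yl](5,7-dimethoxy-2-oxo-2H-chromen-8-yl)methanone (cis; racemate, one enantiomer drawn) | COc1cc(OC)c2ccc(=O)oc2c1[C@H]1C=C(C)CC(C)(C)[C@H]1C(=O)c1c(OC)cc(OC)c2ccc(=O)oc12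
F3 | step 6 | racemate of 14 (the enantiomer of 14 is drawn for the SMILES of 14; equal amount of its mirror image) | COc1cc(OC)c2ccc(=O)oc2c1[C@H]1C=C(C)CC(C)(C)[C@@H]1[C@@H](O)c1c(OC)cc(OC)c2ccc(=O)oc12
F4 | step 6 | (S)-2-methoxy-2-phenylacetate ester of 14 | COc1cc(OC)c2ccc(=O)oc2c1[C@H]1C=C(C)CC(C)(C)[C@@H]1[C@@H](OC(=O)[C@@H](OC)c1ccccc1)c1c(OC)cc(OC)c2ccc(=O)oc12
F5 | step 6 | (S)-2-methoxy-2-phenylacetate ester of the enantiomer of 14 | COc1cc(OC)c2ccc(=O)oc2c1[C@@H]1C=C(C)CC(C)(C)[C@H]1[C@H](OC(=O)[C@@H](OC)c1ccccc1)c1c(OC)cc(OC)c2ccc(=O)oc12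
F0 | step 2 | none | none
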